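Numbering used throughout: C1 = lactone C=O, then C2(Me), C3(=O), C4(Cl), C5(enol C), C6, C7, C8(Me), C9–C11, C12, C13=C14, C15, C16(Me), C17=C18–C19=C20, C21(Me)–O. The cyclohexene is C6-C7-C12-C13-C14-C15 and the cyclohexane is C7–C12.
Cuts, in retrosynthetic order: C4–Cl; O–C1 and C4–C5 (excising C1–C4 leaves a temporary 10-membered C5–O–C21 lactone); C6–C15 and C7–C12 (retro-Diels–Alder); C16–C17; then C6=C7, C13–C14 and C18–C19.
Enabling feature: once the cyclohexene is opened, C16 is doubly allylic. It lies between the Z,Z-diene C17–C20 and an "E,E" diene C12–C15, which is the skipped-diene pattern of an allyl–alkenyl coupling. C5 on C6 and C16 on C15 are cis, the endo pattern that a short C5–O–C21 strap can span.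
Forward: an open-chain ester closes to an 18-membered ring at C16–C17. In the same flask a transannular [4+2] then gives the cyclohexene, the cyclohexane and the 10-membered lactone. Ring expansion 10→14 and chlorination follow.
Stereochemistry: C21 comes from (S)- and C16 from (R)-but-3-yn-2-ol (inversion at Pd), and C8 from an Evans methylation. C6, C7, C12 and C15 are set in the cycloaddition by C16, a removable C14 silyl group and the strap. C2 is set by equilibration, and the Z,Z-diene comes from diimide reduction and a (Z)-distannylethene.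

Key step: step 15

Assumption: C2, flanked by the C1 ester and the C3 ketone, is configurationally labile, and the (2S) epimer is taken as the more stable one in the 14-membered ring; C3–C5 is written as the diketone in 29–31 and as the enol tautomer of the given structure in 32.

Step 1
Reactants: 1 (S)-but-3-yn-2-ol
Product: 2 (S)-4-iodobut-3-yn-2-ol
Conditions: NIS, AgNO3 (cat.), acetone, rt
Reagents that add atoms: N-iodosuccinimide, O=C1CCC(=O)N1I
Why: Silver-catalysed electrophilic iodination of the terminal alkyne C–H should give the 1-iodoalkyne without touching the carbinol centre (future C21).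

Step 2
Reactants: 2 (S)-4-iodobut-3-yn-2-ol
Product: 3 (2S,3Z)-4-iodobut-3-en-2-ol
Conditions: 2-nitrobenzenesulfonohydrazide, Et3N, THF/i-PrOH, rt
Reagents that add atoms: none
Why: Diimide reduction (concerted syn delivery of two H atoms) should give the (Z)-iodoalkene, which fixes the C19=C20 geometry and leaves the C–I bond intact.

Step 3
Reactants: 4 acetylene; 5 hexabutyldistannane
Product: 6 (Z)-1,2-bis(tributylstannyl)ethene
Conditions: Pd(PPh3)4 (cat.), dioxane, 60 °C, acetylene (1 atm)
Reagents that add atoms: none
Why: Palladium-catalysed syn-distannylation of an alkyne puts both tin groups on the same side and should give the (Z)-distannane, the source of C17=C18.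

Step 4
Reactants: 3 (2S,3Z)-4-iodobut-3-en-2-ol; 6 (Z)-1,2-bis(tributylstannyl)ethene
Product: 7 (2S,3Z,5Z)-6-(tributylstannyl)hexa-3,5-dien-2-ol
Conditions: 6 (2.5 equiv), PdCl2(MeCN)2 (cat.), DMF, rt, dark
Reagents that add atoms: none
Why: Stille coupling proceeds with retention at both alkenyl partners and should give the (Z,Z)-dienylstannane, the excess of 6 holding the reaction at mono-coupling.

Step 5
Reactants: 7 (2S,3Z,5Z)-6-(tributylstannyl)hexa-3,5-dien-2-ol; 8 2-(diethoxyphosphoryl)acetic acid
Product: 9 (2S,3Z,5Z)-6-(tributylstannyl)hexa-3,5-dien-2-yl 2-(diethoxyphosphoryl)acetate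
Conditions: DCC, DMAP (cat.), CH2Cl2, 0 °C to rt
Reagents that add atoms: none
Why: Steglich esterification acylates the alcohol at oxygen under near-neutral conditions, so C21 keeps its configuration and the acid-sensitive dienylstannane should survive.

Step 6
Reactants: 10 (R)-4-benzyl-1,3-oxazolidin-2-one; 11 hept-6-ynoic acid
Product: 12 (R)-4-benzyl-3-(hept-6-ynoyl)-1,3-oxazolidin-2-one
Conditions: DCC, DMAP (cat.), CH2Cl2, 0 °C to rt
Reagents that add atoms: none
Why: Carbodiimide/DMAP N-acylation attaches the acid to the auxiliary needed for the Evans alkylation.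

Step 7
Reactants: 12 (R)-4-benzyl-3-(hept-6-ynoyl)-1,3-oxazolidin-2-one
Product: 14 (R)-4-benzyl-3-[(2R)-2-methylhept-6-ynoyl]-1,3-oxazolidin-2-one, via sodium Z-enolate 13 (not isolated)
Conditions: NaHMDS, THF, −78 °C; MeI
Reagents that add atoms: iodomethane, CI
Why: Evans asymmetric alkylation: the chelated (Z)-enolate is methylated on the face opposite the benzyl group, which should set C8 as (R), and the imide α-proton is removed in preference to the much less acidic alkyne C–H.

Step 8
Reactants: 14 (R)-4-benzyl-3-[(2R)-2-methylhept-6-ynoyl]-1,3-oxazolidin-2-one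
Product: 15 (2R)-2-methylhept-6-yn-1-ol
Conditions: LiBH4, H2O (1 equiv), Et2O, 0 °C
Reagents that add atoms: none
Why: Reductive cleavage of the imide with LiBH4 should give the primary alcohol without epimerising C8, and the alkyne is inert.

Step 9
Reactants: 15 (2R)-2-methylhept-6-yn-1-ol
Product: 17 (2R,6E)-7-iodo-2-methylhept-6-en-1-ol, via alkenylzirconocene 16 (not isolated)
Conditions: Cp2Zr(H)Cl (2.2 equiv), THF, rt; I2, 0 °C
Reagents that add atoms: iodine, II
Why: Hydrozirconation (syn addition, Zr at the terminal carbon, one further equivalent consumed by the OH) followed by iodinolysis with retention should give the (E)-iodoalkene, the future C12=C13.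

Step 10
Reactants: 17 (2R,6E)-7-iodo-2-methylhept-6-en-1-ol; 18 (R)-but-3-yn-2-ol
Product: 19 (2R,6E,10R)-2-methylundec-6-en-8-yne-1,10-diol
Conditions: PdCl2(PPh3)2 (cat.), CuI (cat.), Et3N, THF, rt
Reagents that add atoms: none
Why: Sonogashira coupling forms C13–C14 with retention of the E geometry, tolerates both free hydroxy groups and brings in the C16 carbinol centre from the chiral pool.

Step 11
Reactants: 19 (2R,6E,10R)-2-methylundec-6-en-8-yne-1,10-diol
Product: 20 (2R,6E,8Z,10R)-8-[benzyl(dimethyl)silyl]-2-methylundeca-6,8-diene-1,10-diol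
Conditions: BnMe2SiH, [Cp*Ru(MeCN)3]PF6 (cat.), CH2Cl2, 0 °C to rt
Reagents that add atoms: benzyldimethylsilane, C[SiH](C)Cc1ccccc1
Why: Ruthenium-catalysed trans-hydrosilylation should place silicon on the alkyne carbon distal to the propargylic OH (C14) and H on C15 from the opposite side, so C16 and C11 are both outside substituents of the diene and the silyl group is cis to C16, where it later acts as a steric control element.

Step 12
Reactants: 20 (2R,6E,8Z,10R)-8-[benzyl(dimethyl)silyl]-2-methylundeca-6,8-diene-1,10-diol
Product: 21 (2R,6E,8Z,10R)-8-[benzyl(dimethyl)silyl]-10-hydroxy-2-methylundeca-6,8-dienal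
Conditions: TEMPO (cat.), PhI(OAc)2, CH2Cl2, rt
Reagents that add atoms: none
Why: Oxoammonium (TEMPO) oxidation should take the unhindered primary alcohol in preference to the secondary allylic alcohol shielded by the cis silyl group, and it stops at the aldehyde without epimerising C8.

Step 13
Reactants: 21 (2R,6E,8Z,10R)-8-[benzyl(dimethyl)silyl]-10-hydroxy-2-methylundeca-6,8-dienal; 9 (2S,3Z,5Z)-6-(tributylstannyl)hexa-3,5-dien-2-yl 2-(diethoxyphosphoryl)acetate
Product: 22 (2S,3Z,5Z)-6-(tributylstannyl)hexa-3,5-dien-2-yl (2E,4R,8E,10Z,12R)-10-[benzyl(dimethyl)silyl]-12-hydroxy-4-methyltrideca-2,8,10-trienoate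
Conditions: LiCl, i-Pr2NEt, MeCN, rt
Reagents that add atoms: none
Why: Horner–Wadsworth–Emmons olefination under Masamune–Roush conditions should join the two halves as the (E)-enoate C6=C7 and is mild enough for the α-methyl aldehyde, the free alcohol and the stannane.

Step 14
Reactants: 22 hydroxy ester (name as in step 13)
Product: 23 (2S,3Z,5Z)-6-(tributylstannyl)hexa-3,5-dien-2-yl (2E,4R,8E,10Z,12R)-10-[benzyl(dimethyl)silyl]-12-[(methoxycarbonyl)oxy]-4-methyltrideca-2,8,10-trienoate
Conditions: ClCO2Me, pyridine, CH2Cl2, 0 °C
Reagents that add atoms: methyl chloroformate, COC(=O)Cl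
Why: O-acylation with a chloroformate turns the C16 alcohol into an allylic carbonate with retention, since the C–O bond is not touched.

Step 15
Reactants: 23 open-chain stannyl carbonate (name as in step 14)
Product: 25 C14-silylated tricyclic lactone (trans-decalin, C5 on C6 cis to C16 on C15, 10-membered C5–O–C21 lactone holding the Z,Z-diene; spatial arrangement at C6, C7, C8, C12, C15, C16 and C21 as in the target), via 18-membered macrolactone 24 (not isolated)
Conditions: Pd2(dba)3·CHCl3 (cat.), AsPh3, DMF, 40 °C, slow addition (final 1 mM); then BHT, 110 °C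
Reagents that add atoms: none
Why: Pd(0) ionises the C16 carbonate anti to the leaving group (loss of CO2 and methoxide), and tin-to-palladium transfer of the (Z,Z)-dienyl group followed by reductive elimination on the Pd face forms C16–C17 with net inversion; this is the allyl–alkenyl Stille coupling in its macrocyclising form, and macrolactone 24 then undergoes a transannular Diels–Alder reaction on heating. The 18-membered ring closes end to end at the allyl terminus remote from silicon, because the C14 terminus is fully substituted and coupling at C16 keeps the C12–C15 diene conjugated; the [4+2] step then closes the cyclohexene (C6–C15 and C7–C12) and the cyclohexane (chair-like C8–C11 tether) and contracts the macrocycle to the 10-membered lactone. C16 is set by stereospecific inversion of the (R)-carbonate, and C15 and C12 follow from the two outside diene substituents and from the diene face, which C16 fixes: 1,3-allylic strain with the cis C14 silyl group holds H16 in the diene plane, the C16 methyl points away, and the six-atom strap C17–C21–O carries the enoate to the face it occupies. C6 and C7 follow from the (E)-enoate (C5 and C8 trans) and from the endo mode, the only one the short strap can span (C5 cis to C16), which also makes the decalin trans-fused. The C8 methyl must sit axial on the forming chair, a cost that should be outweighed by the methyl/silyl clash in the alternative endo transition state. The step needs ionisation of the carbonate rather than the C21 dienyl ester (the carbonate leaves irreversibly and the Z-alkene at C20 disfavours ionisation), reaction of only one diene (the Z,Z-diene cannot reach a reactive s-cis form), and transmetalation faster than β-hydride loss from the C16 methyl.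

Step 16
Reactants: 25 C14-silylated tricyclic lactone
Product: 26 tricyclic 10-membered lactone (6R,7R,8R,12S,15S,16R,21S; 17Z,19Z)
Conditions: TBAF, wet THF, 0 to 40 °C
Reagents that add atoms: none
Why: Fluoride-induced protodesilylation of the benzyldimethylsilyl alkene (attack at silicon, protonation at the carbon that carried it) should remove the control element and leave C13=C14 in place, the lactone and the dienes being inert to fluoride.

Step 17
Reactants: 26 tricyclic 10-membered lactone; 27 tert-butyl 2-methyl-3-oxobutanoate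
Product: 29 tert-butyl 2-methyl-3,5-dioxopentanoate carrying the decalin at C5 (C6) and a free C21–OH (6R,7R,8R,12S,15S,16R,21S; C2 epimers), via ketoester dianion 28 (not isolated)
Conditions: 27 (4 equiv), NaH, THF, 0 °C; n-BuLi, 0 °C; then 26, 0 °C to rt
Reagents that add atoms: none
Why: Claisen-type acylation of the β-keto ester dianion at its terminal carbon (C4) by the lactone carbonyl forms C4–C5, opens the temporary ring and frees the C21 alkoxide, while the product is shielded as its enolate from a second attack and C6 keeps the more stable equatorial acyl arrangement.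

Step 18
Reactants: 29 seco hydroxy dioxo ester
Product: 31 4-deschloro macrolide (14-membered lactone; 2S,6R,7R,8R,12S,15S,16R,21S), via acylketene 30 (not isolated)
Conditions: toluene (0.5 mM), 110 °C
Reagents that add atoms: none
Why: Thermolysis of the tert-butyl β-keto ester expels tert-butanol to give an acylketene that C21–OH captures at high dilution (acylketene macrolactonisation), C21 is not touched, and C2 arises by ketonisation and should equilibrate through the enol to the more stable (2S) epimer.

Step 19
Reactants: 31 4-deschloro macrolide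
Product: 32 target CNP0477386.1
Conditions: NCS (1.0 equiv), 2,6-lutidine, CH2Cl2, −20 to 0 °C
Reagents that add atoms: N-chlorosuccinimide, O=C1CCC(=O)N1Cl
Why: Electrophilic α-chlorination of the enolised 1,3-diketone should occur at C4, the most nucleophilic carbon (C2 is tertiary and less enolised), and stop after one equivalent at the fully enolised monochloride, while the alkenes are inert to NCS here and C2 stays under the same thermodynamic control.

Compound list
1 | (S)-but-3-yn-2-ol | C[C@H](O)C#C | starting material
2 | (S)-4-iodobut-3-yn-2-ol | C[C@H](O)C#CI | intermediate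
3 | (2S,3Z)-4-iodobut-3-en-2-ol | C[C@H](O)/C=C\I | intermediate
4 | acetylene | C#C | starting material
5 | hexabutyldistannane | CCCC[Sn](CCCC)(CCCC)[Sn](CCCC)(CCCC)CCCC | starting material
6 | (Z)-1,2-bis(tributylstannyl)ethene | CCCC[Sn](CCCC)(CCCC)/C=C\[Sn](CCCC)(CCCC)CCCC | intermediate
7 | (2S,3Z,5Z)-6-(tributylstannyl)hexa-3,5-dien-2-ol | C[C@H](O)/C=C\C=C/[Sn](CCCC)(CCCC)CCCC | intermediate
8 | 2-(diethoxyphosphoryl)acetic acid | CCOP(=O)(CC(=O)O)OCC | starting material
9 | (2S,3Z,5Z)-6-(tributylstannyl)hexa-3,5-dien-2-yl 2-(diethoxyphosphoryl)acetate | CCOP(=O)(OCC)CC(=O)O[C@@H](C)/C=C\C=C/[Sn](CCCC)(CCCC)CCCC | intermediate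
10 | (R)-4-benzyl-1,3-oxazolidin-2-one | O=C1OC[C@@H](Cc2ccccc2)N1 | starting material
11 | hept-6-ynoic acid | C#CCCCCC(=O)O | starting material
12 | (R)-4-benzyl-3-(hept-6-ynoyl)-1,3-oxazolidin-2-one | C#CCCCCC(=O)N1[C@H](Cc2ccccc2)COC1=O | intermediate
13 | sodium (Z)-enolate of 12 | [Na+].C#CCCC/C=C(\[O-])N1[C@H](Cc2ccccc2)COC1=O | intermediate
14 | (R)-4-benzyl-3-[(2R)-2-methylhept-6-ynoyl]-1,3-oxazolidin-2-one | C#CCCC[C@@H](C)C(=O)N1[C@H](Cc2ccccc2)COC1=O | intermediate
15 | (2R)-2-methylhept-6-yn-1-ol | C#CCCC[C@@H](C)CO | intermediate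
16 | (E)-alkenylzirconocene chloride from 15, O-zirconated | Cl[Zr](C1C=CC=C1)(C1C=CC=C1)/C=C/CCC[C@@H](C)CO[Zr](Cl)(C1C=CC=C1)C1C=CC=C1 | intermediate
17 | (2R,6E)-7-iodo-2-methylhept-6-en-1-ol | I/C=C/CCC[C@@H](C)CO | intermediate
18 | (R)-but-3-yn-2-ol | C[C@@H](O)C#C | starting material
19 | (2R,6E,10R)-2-methylundec-6-en-8-yne-1,10-diol | C[C@@H](O)C#C/C=C/CCC[C@@H](C)CO | intermediate
20 | (2R,6E,8Z,10R)-8-[benzyl(dimethyl)silyl]-2-methylundeca-6,8-diene-1,10-diol | C[C@@H](O)/C=C(/C=C/CCC[C@@H](C)CO)[Si](C)(C)Cc1ccccc1 | intermediate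
21 | (2R,6E,8Z,10R)-8-[benzyl(dimethyl)silyl]-10-hydroxy-2-methylundeca-6,8-dienal | C[C@@H](O)/C=C(/C=C/CCC[C@@H](C)C=O)[Si](C)(C)Cc1ccccc1 | intermediate
22 | open-chain hydroxy ester (C16–OH) | CCCC[Sn](CCCC)(CCCC)/C=C\C=C/[C@H](C)OC(=O)/C=C/[C@H](C)CCC/C=C/C(=C/[C@@H](C)O)[Si](C)(C)Cc1ccccc1 | intermediate
23 | open-chain stannyl carbonate (C16–OCO2Me) | CCCC[Sn](CCCC)(CCCC)/C=C\C=C/[C@H](C)OC(=O)/C=C/[C@H](C)CCC/C=C/C(=C/[C@@H](C)OC(=O)OC)[Si](C)(C)Cc1ccccc1 | intermediate
24 | 18-membered macrolactone (6E,12E,14Z,17Z,19Z; 8R,16R,21S; BnMe2Si on C14) | C1C[C@@H](C)/C=C/C(=O)O[C@@H](C)/C=C\C=C/[C@@H](C)/C=C(\[Si](C)(C)Cc2ccccc2)/C=C/C1 | intermediate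
25 | C14-silylated tricyclic 10-membered lactone | O=C1O[C@@H](C)/C=C\C=C/[C@@H](C)[C@@H]2C([Si](C)(C)Cc4ccccc4)=C[C@@H]3CCC[C@@H](C)[C@H]3[C@@H]21 | intermediate
26 | tricyclic 10-membered lactone | O=C1O[C@@H](C)/C=C\C=C/[C@@H](C)[C@@H]2C=C[C@@H]3CCC[C@@H](C)[C@H]3[C@@H]21 | intermediate
27 | tert-butyl 2-methyl-3-oxobutanoate | CC(=O)C(C)C(=O)OC(C)(C)C | starting material
28 | sodium lithium dianion of 27 | [Na+].[Li+].C=C([O-])C(C)=C([O-])OC(C)(C)C | intermediate
29 | seco hydroxy dioxo tert-butyl ester | CC(C)(C)OC(=O)C(C)C(=O)CC(=O)[C@@H]1[C@H]([C@H](C)/C=C\C=C/[C@H](C)O)C=C[C@@H]2CCC[C@@H](C)[C@H]21 | intermediate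
30 | acylketene from 29 | CC(=C=O)C(=O)CC(=O)[C@@H]1[C@H]([C@H](C)/C=C\C=C/[C@H](C)O)C=C[C@@H]2CCC[C@@H](C)[C@H]21 | intermediate
31 | 4-deschloro macrolide | C[C@@H]1C(=O)O[C@@H](C)/C=C\C=C/[C@@H](C)[C@@H]2C=C[C@@H]3CCC[C@@H](C)[C@H]3[C@@H]2C(=O)CC1=O | intermediate
32 | CNP0477386.1 | C[C@@H]1C(=O)O[C@@H](C)/C=C\C=C/[C@@H](C)[C@@H]2C=C[C@@H]3CCC[C@@H](C)[C@H]3[C@@H]2/C(O)=C(/Cl)C1=O | target

Total step count: 19. Longest linear sequence: 14 steps (steps 6–19, from 10 and 11).

Steps most likely to fail

Step 15.
- What may go wrong: β-hydride loss from the π-allylpalladium or oligomerisation may outrun the slow intramolecular tin-to-palladium transfer at high dilution. Facial selectivity in the hot, uncatalysed cycloaddition may also be poor, because the C8 methyl must go axial.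
- Fallback: the two events are separated and the ring is closed at another bond, setting out from 21 and 9.
- The C16 alcohol of 21 is converted with methyl chloroformate into the carbonate aldehyde F1.
- F1 is joined with an excess of 9 in an intermolecular allyl–alkenyl Stille coupling at normal concentration to give the phosphonate aldehyde F2.
- An intramolecular Horner–Wadsworth–Emmons reaction (LiCl, i-Pr2NEt, MeCN, high dilution) closes C6=C7 and gives 24, now isolated.
- A Lewis-acid-promoted transannular Diels–Alder reaction (Me2AlCl, CH2Cl2, −20 °C) leads back to the route at 25.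

Step 17.
- What may go wrong: the strongly basic dianion may enolise the hindered lactone, or the addition may reverse, instead of giving acyl transfer.
- Fallback: setting out from 26, the lactone is first opened with Me2AlN(OMe)Me (from AlMe3 and MeNH(OMe)·HCl, CH2Cl2) to the hydroxy Weinreb amide F3.
- The amide of F3 is then acylated onto dianion 28 through a chelated tetrahedral intermediate, and the route is rejoined at 29.

Step 18.
- What may go wrong: the acylketene may be captured by its own C5 enol oxygen (pyranone formation) or by a second molecule faster than by the hindered C21–OH.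
- Fallback: the ring is closed at C4–C5 instead of O–C1, setting out from 26 by way of F3.
- Heating F3 with 27 in toluene at normal concentration acylates C21–OH by intermolecular ketene capture. The ketene from 27 has no 5-oxo group, and this gives the acetoacetate amide F4.
- The dianion of F4 (LDA, THF, high dilution, −78 to 0 °C) attacks the Weinreb amide intramolecularly, and the route is rejoined at 31.

Further compounds
F1 | step 15 | (2R,3Z,5E,10R)-4-[benzyl(dimethyl)silyl]-10-methyl-11-oxoundeca-3,5-dien-2-yl methyl carbonate | C[C@@H](OC(=O)OC)/C=C(/C=C/CCC[C@@H](C)C=O)[Si](C)(C)Cc1ccccc1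
F2 | step 15 | (2S,3Z,5Z,7R,8Z,10E,15R)-9-[benzyl(dimethyl)silyl]-7,15-dimethyl-16-oxohexadeca-3,5,8,10-tetraen-2-yl 2-(diethoxyphosphoryl)acetate | CCOP(=O)(OCC)CC(=O)O[C@@H](C)/C=C\C=C/[C@@H](C)/C=C(\[Si](C)(C)Cc1ccccc1)/C=C/CCC[C@@H](C)C=O
F3 | step 17 | hydroxy Weinreb amide (C5 N-methoxy-N-methylamide, free C21–OH) | CON(C)C(=O)[C@@H]1[C@H]([C@H](C)/C=C\C=C/[C@H](C)O)C=C[C@@H]2CCC[C@@H](C)[C@H]21
F4 | step 18 | C21 2-methyl-3-oxobutanoate of the Weinreb amide | CON(C)C(=O)[C@@H]1[C@H]([C@H](C)/C=C\C=C/[C@H](C)OC(=O)C(C)C(C)=O)C=C[C@@H]2CCC[C@@H](C)[C@H]21
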